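**Plan**

- The target is luteolin carrying methyl ethers at O5 and O7 and two additional methoxy groups at C6 and C8. The retrosynthesis cuts, in order, the two C-O bonds of a diphenylmethylene ketal masking the 3',4'-catechol, the C6-OMe and C8-OMe bonds (back to C-Br), the O5-Me and O7-Me bonds, and the two C-Br bonds, arriving at luteolin.
- Enabling feature: C6 and C8 are the only C-H carbons of ring A, and each lies between two oxygen-bearing carbons (C5/C7 and C7/C8a). They are therefore the nucleophilic sites that accept bromine, and the two C-Br bonds become the handles for C-O bond formation.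
- Forward order: rings A, B and C all come intact from luteolin. Only a temporary dioxole on ring B is closed (step 1) and opened again (step 5). The sequence is ketal formation, dibromination, O-methylation, double methoxylation, ketal cleavage.
- Stereochemistry: the target is achiral and has no stereocentre, so no stereocontrol is needed.

Key step: step 4

Remark: flavone numbering is used throughout (O1, C2, C3, C4, C4a, C5 to C8, C8a; ring B carbons primed). Luteolin, dichlorodiphenylmethane, N-bromosuccinimide, iodomethane and NaOMe (as its methanol solution) are taken as commercial.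

**Route**

Step 1
Reactants: 1 luteolin; 2 dichlorodiphenylmethane
Product: 3 2-(2,2-diphenyl-1,3-benzodioxol-5-yl)-5,7-dihydroxy-4H-chromen-4-one
Conditions: Ph2CCl2 (1.5 equiv), Ph2O, 175 °C, 30 min
Reagents that add atoms: dichlorodiphenylmethane, ClC(Cl)(c1ccccc1)c1ccccc1
Why: Thermal double O-alkylation of the catechol by the geminal dichloride (diphenylmethylene ketal formation) should be selective because only the vicinal 3',4'-hydroxyls can close the five-membered dioxole, whereas a single aryloxy(chloro)diphenylmethane link at O5 or O7 cannot cyclise and is hydrolysed back to the phenol on work-up.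

Step 2
Reactants: 3 2-(2,2-diphenyl-1,3-benzodioxol-5-yl)-5,7-dihydroxy-4H-chromen-4-one; 4 N-bromosuccinimide
Product: 5 6,8-dibromo-2-(2,2-diphenyl-1,3-benzodioxol-5-yl)-5,7-dihydroxy-4H-chromen-4-one
Conditions: NBS (2.05 equiv), DMF, 0 °C to rt, dark
Reagents that add atoms: N-bromosuccinimide, O=C1CCC(=O)N1Br
Why: Electrophilic aromatic bromination with NBS should go only to C6 and C8, the two free positions of the phloroglucinol-type ring A that are each ortho or para to both free hydroxyls, while ring B and C3 are deactivated by conjugation with the pyranone carbonyl.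

Step 3
Reactants: 5 6,8-dibromo-2-(2,2-diphenyl-1,3-benzodioxol-5-yl)-5,7-dihydroxy-4H-chromen-4-one; 6 iodomethane
Product: 7 6,8-dibromo-2-(2,2-diphenyl-1,3-benzodioxol-5-yl)-5,7-dimethoxy-4H-chromen-4-one
Conditions: MeI (6 equiv), K2CO3 (6 equiv), DMF, 45 °C, sealed vessel
Reagents that add atoms: iodomethane, CI
Why: Williamson ether synthesis in which the acidic 7-OH between two bromines and, with excess reagent in DMF, the hydrogen-bonded 5-OH are O-methylated, C-alkylation being excluded because C6 and C8 are blocked, and the ketal and the aryl bromides are inert to K2CO3.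

Step 4
Reactants: 7 6,8-dibromo-2-(2,2-diphenyl-1,3-benzodioxol-5-yl)-5,7-dimethoxy-4H-chromen-4-one; 8 NaOMe
Product: 9 2-(2,2-diphenyl-1,3-benzodioxol-5-yl)-5,6,7,8-tetramethoxy-4H-chromen-4-one
Conditions: NaOMe (30% in MeOH, 10 equiv), CuBr (0.4 equiv), anhydrous DMF, 110 °C, N2
Reagents that add atoms: NaOMe, [Na+].[O-]C
Why: Methoxide exchanges for bromide on CuBr to give a monovalent copper methoxide, which adds oxidatively into each aryl C-Br bond; the resulting aryl methoxide species of trivalent copper reductively eliminates the aryl methyl ether and returns monovalent copper. The closest known reaction type is the Ullmann-type CuBr-catalysed methanolysis of aryl bromides with NaOMe in DMF, a reaction established on ring A halogenated 5,7-dioxygenated flavones. No ring is closed and no stereocentre is created; the step forms the C6-O and C8-O bonds. Only chemoselectivity is needed, because the bromines already occupy the only two carbons of ring A that lack oxygen, so the substitution pattern is fixed by the substrate. The ketal is inert to base, ring B carries no leaving group, and methoxide addition at C2 of the pyranone is reversible as long as water is excluded. Excess NaOMe and rigorous exclusion of oxygen and moisture should keep substitution ahead of hydrodebromination.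

Step 5
Reactants: 9 2-(2,2-diphenyl-1,3-benzodioxol-5-yl)-5,6,7,8-tetramethoxy-4H-chromen-4-one
Product: 10 2-(3,4-dihydroxyphenyl)-5,6,7,8-tetramethoxy-4H-chromen-4-one (CNP0148178.0)
Conditions: AcOH/H2O 4:1, reflux
Reagents that add atoms: none
Why: Acid-catalysed ketal hydrolysis in which protonation opens the dioxole to a diaryl-stabilised oxocarbenium ion that water captures to release benzophenone and the catechol, while the four aryl methyl ethers and the pyranone are stable to hot aqueous acetic acid.

**Compound list**

1 | luteolin (2-(3,4-dihydroxyphenyl)-5,7-dihydroxy-4H-chromen-4-one) | O=c1cc(-c2ccc(O)c(O)c2)oc2cc(O)cc(O)c12 | starting material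
2 | dichlorodiphenylmethane | ClC(Cl)(c1ccccc1)c1ccccc1 | starting material
3 | 2-(2,2-diphenyl-1,3-benzodioxol-5-yl)-5,7-dihydroxy-4H-chromen-4-one | O=c1cc(-c2ccc3OC(c4ccccc4)(c4ccccc4)Oc3c2)oc2cc(O)cc(O)c12 | intermediate
4 | N-bromosuccinimide | O=C1CCC(=O)N1Br | starting material
5 | 6,8-dibromo-2-(2,2-diphenyl-1,3-benzodioxol-5-yl)-5,7-dihydroxy-4H-chromen-4-one | O=c1cc(-c2ccc3OC(c4ccccc4)(c4ccccc4)Oc3c2)oc2c(Br)c(O)c(Br)c(O)c12 | intermediate
6 | iodomethane | CI | starting material
7 | 6,8-dibromo-2-(2,2-diphenyl-1,3-benzodioxol-5-yl)-5,7-dimethoxy-4H-chromen-4-one | COc1c(Br)c(OC)c2c(=O)cc(-c3ccc4OC(c5ccccc5)(c5ccccc5)Oc4c3)oc2c1Br | intermediate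
8 | NaOMe (sodium methoxide) | [Na+].[O-]C | starting material
9 | 2-(2,2-diphenyl-1,3-benzodioxol-5-yl)-5,6,7,8-tetramethoxy-4H-chromen-4-one | COc1c(OC)c(OC)c2c(=O)cc(-c3ccc4OC(c5ccccc5)(c5ccccc5)Oc4c3)oc2c1OC | intermediate
10 | 2-(3,4-dihydroxyphenyl)-5,6,7,8-tetramethoxy-4H-chromen-4-one | COc1c(OC)c(OC)c2c(=O)cc(-c3ccc(O)c(O)c3)oc2c1OC | target

**Step count**

Total steps: 5. Longest linear sequence: 5.

**Steps most likely to fail**

Step 4. The second substitution at the doubly ortho-substituted positions may stall, with hydrodebromination, methoxide-induced opening of the pyranone or loss of the C5 methyl group taking over. The fallback sets out from compound 5 and runs the same CuBr-catalysed methanolysis (NaOMe in MeOH, CuBr, DMF, reflux) on the free diphenol. There the ring A phenoxide protects the pyranone against nucleophilic attack and the hindrance around each bromine is smaller. This should give 2-(2,2-diphenyl-1,3-benzodioxol-5-yl)-5,7-dihydroxy-6,8-dimethoxy-4H-chromen-4-one F1. Its two phenols are then methylated with MeI and K2CO3 in DMF, and the route is rejoined at compound 9.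

Step 3. O-methylation may stop after the first ether, because the remaining 5-OH is hydrogen-bonded to the carbonyl and now flanked by bromine, and the 2,6-dibromophenoxide at O7 is a weak nucleophile. The fallback sets out from compound 3 and reverses the order of operations. Methylation with MeI and K2CO3 in DMF before any bromine is present should give 2-(2,2-diphenyl-1,3-benzodioxol-5-yl)-5,7-dimethoxy-4H-chromen-4-one F2. Dibromination of this diether with NBS (2.2 equiv, DMF, rt to 50 °C) at C6 and C8, still the most electron-rich positions, returns to the route at compound 7.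

Step 5. Under hot acid the ketal hydrolysis may be accompanied by carbonyl-assisted loss of the C5 methyl ether, or it may remain incomplete. The fallback sets out from compound 9 and cleaves the ketal reductively instead: hydrogenolysis of the two benzylic C-O bonds (H2 at 1 atm, Pd/C, THF/MeOH, rt) under neutral conditions delivers compound 10 directly, with no new intermediate.

**Further compounds**

F1 | step 4 | 2-(2,2-diphenyl-1,3-benzodioxol-5-yl)-5,7-dihydroxy-6,8-dimethoxy-4H-chromen-4-one | COc1c(O)c(OC)c2oc(-c3ccc4OC(c5ccccc5)(c5ccccc5)Oc4c3)cc(=O)c2c1O
F2 | step 3 | 2-(2,2-diphenyl-1,3-benzodioxol-5-yl)-5,7-dimethoxy-4H-chromen-4-one | COc1cc(OC)c2c(=O)cc(-c3ccc4OC(c5ccccc5)(c5ccccc5)Oc4c3)oc2c1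
F0 | step 5 | none | none
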